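# Proposed total synthesis of CNP0122760.1 by Ireland–Claisen ring contraction of a linalool-derived lactone

## Analysis of the target

Atom numbering used throughout: the bicycle is numbered like naphthalene (C1 gem-dimethyl carbon, C2 chain-bearing alkene carbon, C3 methyl-bearing alkene carbon, C4, ring fusion C4a, C5=C6 with the methyl on C6, C7, C8, ring fusion C8a). C9–C10 is the linker, C11 (quaternary, methyl) to C14 are the dioxane carbons, and C15 (methyl) and C16 (carboxyl) are the acid chain.

- The target is (2R)-2-[(3R,6R)-6-methyl-6-{2-[(4aR,8aS)-1,1,3,6-tetramethyl-1,4,4a,7,8,8a-hexahydronaphthalen-2-yl]ethyl}-1,2-dioxan-3-yl]propanoic acid.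
- It is a cis-fused hexahydronaphthalene (ring A: C4a–C5–C6–C7–C8–C8a; ring B: C1–C2–C3–C4–C4a–C8a) joined through C9–C10 to a 1,2-dioxane that carries a 2-propanoic acid.
- There are five stereocentres in two clusters that cannot influence each other: C4a (R) and C8a (S) with cis hydrogens, and C11 (R), C14 (R), C15 (R) on the peroxide half.
- The sensitive groups are the O–O bond (reducing agents, hydrogenation catalysts, low-valent metals, carbanions in the β position), the two alkenes (acid can move the C5=C6 bond), and C15, which is epimerisable and β to a peroxide oxygen.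
- Ring A offers no heteroatom from which the cis pair could be controlled. C11 carries two groups of similar size (methyl and the C10 chain), so no ring-closing addition can be expected to set it selectively.
- The strategy rests on the array C1(=O)–C8a–C4a–C5=C6. With C1 as a carboxyl carbon this is a γ,δ-unsaturated acid, the retron of an ester-enolate Claisen rearrangement. C6 bears a methyl group and is linked to C8a through C7–C8. Before rearrangement C6 can therefore be the methyl carbinol carbon of linalool held in a six-membered lactone.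

## Retrosynthetic reasoning

**Acid.** Target 40 is taken back to its methyl ester 39. The carboxyl group is masked during the olefination and freed last by saponification.

**C9–C10.** Ester 39 comes from diene 38 by saturation of the C9=C10 bond, and 38 from phosphonium salt 23 and aldehyde 36. This is the only bond that separates the two stereochemical clusters, so each half can be made and purified alone. C9 is allylic to the C2=C3 alkene and supports an ylide (37). The peroxide half must be the electrophile, because a carbanion at C10 would expel the peroxide oxygen on C11. The new alkene is the least substituted one in 38, so diimide can remove it without touching O–O.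

**Oxidation levels on the dioxane.** Aldehyde 36 comes from alcohol 35, and the ester carbon C16 from the vinyl group of 32 (through 33 and 34). C16 is kept as an alkene until the ring is closed, because a carbonyl there would cause β-elimination of the C14 leaving group.

**C14–O and C11–O.** Dioxane 32 comes from hydroperoxy mesylate 31 by intramolecular displacement at C14 with inversion. 31 comes from epoxide 30 by opening at the tertiary carbon C11 with inversion. Two stereospecific substitutions are used because a ring-closing addition could not tell the methyl group from the C10 arm on C11.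

**C14–C15 and C12–C13.** Mesylate 30 comes from alcohol 29, made by Z-crotylboration of aldehyde 28. This sets C14 and C15 together and brings in the vinyl group. Aldehyde 28 comes from alkene 27, and 27 from tosylate 25 by allylation at the epoxide CH2 and re-closure of the epoxide onto the tosylate carbon (through 26). C11 is taken from (S)-2-methylglycidol 24 and no bond to it is broken before step 21.

**Alkene position in ring B.** Salt 23 comes from allylic alcohol 22 and this from enal 21. Conjugation with the C9 carbonyl makes the C2=C3 position the only stable one, so the alkene isomers and C2 epimers 18, 19 and 20 that ring B closure gives all converge on 21.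

**C1–C2.** Bicycle 18 comes from tertiary alcohol 17 by cation–olefin closure. The C1 cation is attacked by C2 of the chain alkene, which places the charge on the tertiary C3 and forms a six-membered ring from two cis arms. The C1 carbinol comes from ester 16 and acid 15, since a gem-dimethyl carbon next to C8a is what a carboxyl carbon becomes after two methyl additions.

**C4a–C8a (key disconnection).** Acid 15 comes from lactone 12. In the silyl ketene acetal 13 the unit C8a=C1–O–C6–C5=C4a is an allyl vinyl ether. The [3,3] shift forms C4a–C8a, breaks C6–O, closes ring A, makes both ring-fusion stereocentres and places the alkene at C5=C6 with its methyl group.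

**C4a=C5.** Lactone 12 comes from vinyl lactone 7 and diene 11 by cross-metathesis, which sets the E geometry needed for the cis outcome. It is done on the lactone, because in 1 the two alkenes would undergo ring-closing metathesis.

**Lactone and chain.** Lactone 7 comes from (R)-linalool 1 by cleavage of the trisubstituted alkene (lactol 2), one-carbon homologation with ylide 4 from salt 3 (enol ether 5), hydrolysis (lactol 6) and oxidation. Diene 11 comes from alcohol 10, made from pent-1-en-4-yne 8 by carboalumination (alane 9), which fixes the E trisubstituted alkene.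

## Alternatives that were turned down

**Alternative 1:** Diels–Alder on a ring B dienone, then alkene transposition.
- Disconnection: C4a–C5 and C8–C8a, so ring A is made by [4+2] cycloaddition onto a finished ring B.
- Forward key step: the achiral cross-conjugated dienone A1 reacts at its C4a=C8a alkene with siloxy diene A2 under a chiral boron Lewis acid, endo, to give the cis-fused octalenone A3.
- For: ring B with its gem-dimethyl group, the C2=C3 alkene and the C9 oxygen is complete before any stereocentre exists, so the alkene-position problem of ring B does not arise. Cis fusion follows from suprafacial addition, and the step is catalytic and convergent. On these points it is stronger than the chosen route.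
- Against: A3 carries a C4 ketone and a C5 silyloxy group that the target lacks, and its alkene is at C6=C7. Removing the hindered enone carbonyl and moving the alkene to C5=C6 with loss of the C5 oxygen needs several redox steps. In these steps C4a is α to the ketone and can epimerise to the trans-fused series. The dienophile carbon C8a is next to the quaternary C1, so the cycloaddition is sterically slow, and the catalyst must distinguish the enantiotopic faces of a flat dienone.
- Comparison: the chosen strategy delivers ring A at the final oxidation level with the alkene already in place, and needs no corrections next to the stereocentres.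

**Alternative 2:** Terpene-cyclase bicyclisation of an acyclic allylic diphosphate.
- Disconnection: C4a–C8a and C1–C2 in one operation.
- Forward key step: a terpene cyclase ionises the tertiary allylic diphosphate A4 and closes rings A and B in sequence to the cis-fused acetate A5.
- For: one step forms both rings and both stereocentres and can place both alkenes. No chemical sequence matches this step economy, and on this point it is clearly stronger.
- Against: it needs an enzyme that accepts A4 and gives this skeleton, this fusion and this enantiomer. That cannot be derived from the structure and would have to be found or evolved. A4 is a solvolytically labile tertiary allylic diphosphate. Monocyclic products, other deprotonation sites and capture by water are all open outcomes.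
- Comparison: the chosen route uses reactions whose stereochemical course follows from geometry and that run with ordinary reagents.

**Alternative 3:** Catalytic asymmetric Diels–Alder assembly of ring A.
- Disconnection: C4a–C8a and C7–C8.
- Forward key step: triene acetate A6 (diene part C4a to C7) and acrylate A7 combine under a chiral oxazaborolidinium acid, endo, to give the cyclohexene ester A8.
- For: one catalytic step from achiral materials gives essentially the same ring A intermediate as 16. Both directing effects (ortho to the C4a substituent, para to the C6 methyl) agree. It needs fewer steps than the sequence from 1 to 15 and no stoichiometric chiral material. On step economy it is as strong or stronger.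
- Against: both the cis relation (endo against exo) and the absolute configuration depend on the fit between catalyst and an open-chain 1,3-disubstituted diene, with an acrylate as a weakly activated dienophile. The strongly acidic catalyst must coexist with an acid-sensitive skipped triene and a Lewis-basic allylic acetate. Any exo pathway gives the trans isomer.
- Comparison: in the chosen strategy the trans isomer is geometrically excluded and the absolute configuration comes from the chiral pool by an intramolecular transfer. Alternative 3 is kept as the fallback for the key step.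

Key step: step 8

## Remarks on the chemistry (assumptions)

- Compounds 18, 19 and 20 are expected as mixtures of ring B alkene isomers (C3=C4 as main isomer, with the C2=C3 and exocyclic C3-methylene isomers) and of C2 epimers. Each is listed as its expected main isomer, and all converge on the single enal 21 in step 13.
- Enol ether 5 and diene 38 are E/Z mixtures at a double bond that is removed later.
- Commercial (R)-linalool and (S)-2-methylglycidol are taken as enantiomerically pure.

## Route

### Part 1: lactone 7 from (R)-linalool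

Step 1
Reactants: 1 (R)-linalool [(3R)-3,7-dimethylocta-1,6-dien-3-ol]
Product: 2 (5R)-5-ethenyl-5-methyloxolan-2-ol (lactol; both anomers)
Conditions: O3 (1 equiv, Sudan Red 7B as end-point indicator), CH2Cl2/MeOH, −78 °C; then Me2S, −78 °C → rt
Reagents that add atoms: ozone, [O-][O+]=O
Why: Ozonolysis is much faster at the electron-rich trisubstituted alkene than at the vinyl group, so one equivalent should cleave only the former; the hydroxy aldehyde closes to the five-membered lactol and the carbinol centre is untouched.

Step 2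
Reactants: 2 (5R)-5-ethenyl-5-methyloxolan-2-ol; 3 (methoxymethyl)triphenylphosphonium chloride
Product: 5 (3R)-7-methoxy-3-methylhepta-1,6-dien-3-ol (E/Z mixture at the enol ether), via methoxymethylene ylide 4 (not isolated)
Conditions: 3 (2.6 equiv), KOt-Bu (2.5 equiv), THF, 0 °C; then 2, 0 °C → rt
Reagents that add atoms: none
Why: Wittig one-carbon homologation of a lactol through its open hydroxy aldehyde form; the excess ylide also takes the hydroxyl proton, and the tertiary alkoxide does not interfere.

Step 3
Reactants: 5 (3R)-7-methoxy-3-methylhepta-1,6-dien-3-ol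
Product: 6 (6R)-6-ethenyl-6-methyloxan-2-ol (lactol; both anomers)
Conditions: 0.5 M aq. HCl, THF, 0 °C → rt
Reagents that add atoms: water, O
Why: Enol ether hydrolysis; the oxocarbenium ion is trapped by the tertiary hydroxyl to give the six-membered lactol, and the dilute acid at low temperature should not ionise the allylic carbinol.

Step 4
Reactants: 6 (6R)-6-ethenyl-6-methyloxan-2-ol
Product: 7 (6R)-6-ethenyl-6-methyloxan-2-one
Conditions: TEMPO (0.1 equiv), PhI(OAc)2 (1.3 equiv), CH2Cl2, rt
Reagents that add atoms: none
Why: Oxoammonium-mediated oxidation of a lactol to the lactone; a chromium oxidant is avoided because it could cause oxidative transposition at the tertiary allylic oxygen.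

### Part 2: chain partner 11

Step 5
Reactants: 8 pent-1-en-4-yne
Product: 10 (2E)-3-methylhexa-2,5-dien-1-ol, via alkenylalane 9 (not isolated)
Conditions: Me3Al (2 equiv), Cp2ZrCl2 (0.25 equiv), CH2Cl2, 0 °C → rt; then n-BuLi, THF, −78 °C; (CH2O)n, −78 °C → rt; dilute HCl work-up
Reagents that add atoms: trimethylaluminium, C[Al](C)C; paraformaldehyde (as formaldehyde), C=O
Why: Zirconium-catalysed carboalumination (Negishi) adds methyl and aluminium syn across the terminal alkyne with methyl on the inner carbon; hydroxymethylation of the aluminate with retention fixes the E trisubstituted alkene. The isolated terminal alkene is inert under these conditions.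

Step 6
Reactants: 10 (2E)-3-methylhexa-2,5-dien-1-ol
Product: 11 tert-butyl{[(2E)-3-methylhexa-2,5-dien-1-yl]oxy}diphenylsilane
Conditions: TBDPSCl (1.1 equiv), imidazole (2 equiv), CH2Cl2, 0 °C → rt
Reagents that add atoms: tert-butyl(chloro)diphenylsilane, CC(C)(C)[Si](Cl)(c1ccccc1)c1ccccc1
Why: Standard silylation; the bulky, weakly Lewis-basic silyl ether is chosen because it must survive amide base, methyl organometallics and the Lewis acid of step 11.

### Part 3: key-step precursor and ring contraction

Step 7
Reactants: 7 (6R)-6-ethenyl-6-methyloxan-2-one; 11 tert-butyl{[(2E)-3-methylhexa-2,5-dien-1-yl]oxy}diphenylsilane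
Product: 12 (6R)-6-[(1E,4E)-6-{[tert-butyl(diphenyl)silyl]oxy}-4-methylhexa-1,4-dien-1-yl]-6-methyloxan-2-one
Conditions: 11 (3 equiv), second-generation Hoveyda–Grubbs catalyst [RuCl2(H2IMes)(=CH–C6H4-2-OiPr), 5 mol%], CH2Cl2, 40 °C, argon purge
Reagents that add atoms: none
Why: Olefin cross-metathesis between a hindered vinyl group that does not homodimerise and an excess of an unhindered terminal alkene; the fully substituted C6 enforces the E alkene. The trisubstituted alkene of 11 does not take part.

Step 8
Reactants: 12 (6R)-6-[(1E,4E)-6-{[tert-butyl(diphenyl)silyl]oxy}-4-methylhexa-1,4-dien-1-yl]-6-methyloxan-2-one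
Product: 15 (1S,2R)-2-[(2E)-4-{[tert-butyl(diphenyl)silyl]oxy}-2-methylbut-2-en-1-yl]-4-methylcyclohex-3-ene-1-carboxylic acid, via silyl ketene acetal 13 (not isolated), via trimethylsilyl ester 14 (not isolated)
Conditions: LDA (1.2 equiv), THF, −78 °C; Me3SiCl/Et3N (1.5 equiv), −78 °C → rt; solvent change to toluene, 105 °C; then 1 M HCl, THF, rt
Reagents that add atoms: none
Why: Deprotonation at C8a and O-silylation give the cyclic silyl ketene acetal 13, in which C8a=C1–O–C6–C5=C4a is an allyl vinyl ether. On heating, a [3,3]-sigmatropic shift forms C4a–C8a and breaks C6–O to give silyl ester 14, which the acidic work-up hydrolyses to 15; the closest known reaction type is the Ireland–Claisen ring contraction of alkenyl lactones to cycloalkene carboxylic acids. Ring A (C4a–C5–C6–C7–C8–C8a) closes by this sigmatropic ring contraction, and because the C7–C8 tether joins the two termini C8a and C6, only a boat transition state can be reached. C8a is set by the C6 carbinol configuration, since only the alkenyl group of the (R)-centre, held axial, can reach one face of the ketene acetal. C4a is set by the E geometry of the C4a=C5 alkene, which in that boat puts the C4 chain on the same side as C1. The step needs complete chirality transfer and the cis relation; both are secured because the chair is geometrically excluded and C7 must end cis to C4a in the new ring alkene, which leaves one arrangement. The C5=C6 alkene is formed regiospecifically with its methyl group, and the stereocentre at C6 is consumed.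

### Part 4: ring B and the phosphonium salt

Step 9
Reactants: 15 (1S,2R)-2-[(2E)-4-{[tert-butyl(diphenyl)silyl]oxy}-2-methylbut-2-en-1-yl]-4-methylcyclohex-3-ene-1-carboxylic acid
Product: 16 methyl (1S,2R)-2-[(2E)-4-{[tert-butyl(diphenyl)silyl]oxy}-2-methylbut-2-en-1-yl]-4-methylcyclohex-3-ene-1-carboxylate
Conditions: Me3SiCHN2 (1.3 equiv), toluene/MeOH (4:1), 0 °C → rt
Reagents that add atoms: (trimethylsilyl)diazomethane, C[Si](C)(C)C=[N+]=[N-]
Why: Esterification under neutral conditions, so the C8a centre α to the carboxyl group is not exposed to base.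

Step 10
Reactants: 16 methyl (1S,2R)-2-[(2E)-4-{[tert-butyl(diphenyl)silyl]oxy}-2-methylbut-2-en-1-yl]-4-methylcyclohex-3-ene-1-carboxylate
Product: 17 2-[(1S,2R)-2-[(2E)-4-{[tert-butyl(diphenyl)silyl]oxy}-2-methylbut-2-en-1-yl]-4-methylcyclohex-3-en-1-yl]propan-2-ol
Conditions: MeLi (3 equiv), CeCl3 (3 equiv, dried), THF, −78 → 0 °C
Reagents that add atoms: methyllithium, [Li]C
Why: Double addition of a methyl organocerium reagent to the ester; the low basicity of the cerium reagent suppresses enolisation of the intermediate methyl ketone, so C8a keeps its configuration.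

Step 11
Reactants: 17 2-[(1S,2R)-2-[(2E)-4-{[tert-butyl(diphenyl)silyl]oxy}-2-methylbut-2-en-1-yl]-4-methylcyclohex-3-en-1-yl]propan-2-ol
Product: 18 tert-butyl{[(4aS,8aS)-1,1,3,6-tetramethyl-1,2,4a,7,8,8a-hexahydronaphthalen-2-yl]methoxy}diphenylsilane (main isomer of an alkene-isomer mixture; C2 epimers)
Conditions: SnCl4 (1.2 equiv), CH2Cl2, −78 → −30 °C; aq. NaHCO3
Reagents that add atoms: none
Why: Tertiary-carbinol-initiated cation–olefin cyclisation: the C1 cation is attacked by C2 of the trisubstituted alkene (Markovnikov, charge to tertiary C3) through a six-membered transition state open to the cis arms, and loss of a proton ends the reaction. The ring-fusion centres are not involved; the position of the new alkene is left open here and is fixed in step 13.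

Step 12
Reactants: 18 tert-butyl{[(4aS,8aS)-1,1,3,6-tetramethyl-1,2,4a,7,8,8a-hexahydronaphthalen-2-yl]methoxy}diphenylsilane (mixture)
Product: 19 [(4aS,8aS)-1,1,3,6-tetramethyl-1,2,4a,7,8,8a-hexahydronaphthalen-2-yl]methanol (main isomer of the mixture)
Conditions: Bu4NF (1.5 equiv), THF, rt
Reagents that add atoms: none
Why: Fluoride cleavage of the silyl ether; no other group responds to fluoride.

Step 13
Reactants: 19 [(4aS,8aS)-1,1,3,6-tetramethyl-1,2,4a,7,8,8a-hexahydronaphthalen-2-yl]methanol (mixture)
Product: 21 (4aR,8aS)-1,1,3,6-tetramethyl-1,4,4a,7,8,8a-hexahydronaphthalene-2-carbaldehyde, via unconjugated aldehyde 20 (not isolated)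
Conditions: Dess–Martin periodinane (1.3 equiv), NaHCO3, CH2Cl2, 0 °C → rt; aqueous work-up; then KOH (0.1 M), MeOH, rt
Reagents that add atoms: none
Why: Oxidation gives β,γ-unsaturated aldehydes whose acidic C2–H lets base move the alkene into conjugation, as in the isomerisation of α- to β-cyclocitral. Every alkene isomer and C2 epimer should end as the one tetrasubstituted enal; the ring A alkene and the ring-fusion centres have no acidic neighbours and stay.

Step 14
Reactants: 21 (4aR,8aS)-1,1,3,6-tetramethyl-1,4,4a,7,8,8a-hexahydronaphthalene-2-carbaldehyde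
Product: 22 [(4aR,8aS)-1,1,3,6-tetramethyl-1,4,4a,7,8,8a-hexahydronaphthalen-2-yl]methanol
Conditions: NaBH4 (1.2 equiv), CeCl3·7H2O (1 equiv), MeOH, 0 °C
Reagents that add atoms: none
Why: Luche 1,2-reduction of the hindered enal to the allylic alcohol without conjugate reduction.

Step 15
Reactants: 22 [(4aR,8aS)-1,1,3,6-tetramethyl-1,4,4a,7,8,8a-hexahydronaphthalen-2-yl]methanol
Product: 23 {[(4aR,8aS)-1,1,3,6-tetramethyl-1,4,4a,7,8,8a-hexahydronaphthalen-2-yl]methyl}triphenylphosphonium bromide
Conditions: Ph3P·HBr (1.1 equiv), MeOH, rt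
Reagents that add atoms: triphenylphosphine hydrobromide, [Br-].[PH+](c1ccccc1)(c1ccccc1)c1ccccc1
Why: Direct conversion of a β-cyclogeraniol-type allylic alcohol into its phosphonium salt, as practised in carotenoid chemistry; the stabilised allyl cation is captured by phosphine at the primary terminus, and the mild acid should leave the ring A alkene in place.

### Part 5: dioxane aldehyde 36

Step 16
Reactants: 24 (S)-2-methylglycidol {[(2S)-2-methyloxiran-2-yl]methanol}
Product: 25 [(2R)-2-methyloxiran-2-yl]methyl 4-methylbenzenesulfonate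
Conditions: TsCl (1.1 equiv), Et3N (1.5 equiv), DMAP (cat.), CH2Cl2, 0 °C
Reagents that add atoms: 4-toluenesulfonyl chloride, Cc1ccc(cc1)S(Cl)(=O)=O
Why: Sulfonylation of the primary alcohol; no bond to the quaternary centre is touched (the descriptor changes only through the priority rules).

Step 17
Reactants: 25 [(2R)-2-methyloxiran-2-yl]methyl 4-methylbenzenesulfonate
Product: 27 (2R)-2-(but-3-en-1-yl)-2-methyloxirane, via hydroxy tosylate 26 (not isolated)
Conditions: allylMgCl (1.3 equiv), CuI (10 mol%), THF, −40 °C; aq. NH4Cl; then K2CO3, MeOH, rt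
Reagents that add atoms: allylmagnesium chloride, C=CC[Mg]Cl
Why: Copper-catalysed Grignard opening at the unhindered epoxide CH2 (which becomes C12) is faster than displacement at the neopentyl-like tosylate carbon; the tertiary alkoxide then closes the new epoxide onto that carbon (C10). C11 keeps all four bonds, so its configuration is retained.

Step 18
Reactants: 27 (2R)-2-(but-3-en-1-yl)-2-methyloxirane
Product: 28 3-[(2R)-2-methyloxiran-2-yl]propanal
Conditions: O3, CH2Cl2, −78 °C; then PPh3, −78 °C → rt; used without delay
Reagents that add atoms: ozone, [O-][O+]=O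
Why: Ozonolysis with reductive work-up under neutral conditions, which the acid-sensitive 2,2-disubstituted epoxide tolerates.

Step 19
Reactants: 28 3-[(2R)-2-methyloxiran-2-yl]propanal
Product: 29 (3S,4S)-3-methyl-6-[(2R)-2-methyloxiran-2-yl]hex-1-en-4-ol
Conditions: (S,S)-diisopropyl tartrate (Z)-crotylboronate (1.5 equiv), 4 Å molecular sieves, toluene, −78 °C; aq. NaOH work-up
Reagents that add atoms: diisopropyl (4S,5S)-2-[(2Z)-but-2-en-1-yl]-1,3,2-dioxaborolane-4,5-dicarboxylate, C/C=C\CB1O[C@H](C(=O)OC(C)C)[C@@H](C(=O)OC(C)C)O1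
Why: Roush crotylboration through a closed chair transition state: the Z-crotyl unit gives the syn relation of C14–OH and C15–CH3, and the (S,S)-tartrate directs attack to the Re face of the aldehyde, which gives the (3S,4S) alcohol. The reagent carries no Lewis acid that would open the epoxide; any minor diastereomer is removed by chromatography here or at 32.

Step 20
Reactants: 29 (3S,4S)-3-methyl-6-[(2R)-2-methyloxiran-2-yl]hex-1-en-4-ol
Product: 30 (3S,4S)-3-methyl-6-[(2R)-2-methyloxiran-2-yl]hex-1-en-4-yl methanesulfonate
Conditions: MsCl (1.3 equiv), Et3N (2 equiv), CH2Cl2, 0 °C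
Reagents that add atoms: methanesulfonyl chloride, CS(Cl)(=O)=O
Why: Sulfonylation with retention at C14; it also blocks the hydroxyl, which would otherwise open the epoxide to a tetrahydrofuran in the next step.

Step 21
Reactants: 30 (3S,4S)-3-methyl-6-[(2R)-2-methyloxiran-2-yl]hex-1-en-4-yl methanesulfonate
Product: 31 (3S,4S,7S)-7-hydroperoxy-8-hydroxy-3,7-dimethyloct-1-en-4-yl methanesulfonate
Conditions: anhydrous H2O2 in Et2O (10 equiv), H3PMo12O40 (3 mol%), Et2O, rt
Reagents that add atoms: hydrogen peroxide, OO
Why: Acid-catalysed perhydrolysis of a 2,2-disubstituted epoxide takes place at the tertiary carbon, anti to the departing oxygen, which should set C11 by inversion and leave C10 as the primary alcohol. The mesylate and the terminal alkene are inert to these conditions.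

Step 22
Reactants: 31 (3S,4S,7S)-7-hydroperoxy-8-hydroxy-3,7-dimethyloct-1-en-4-yl methanesulfonate
Product: 32 [(3S,6R)-6-[(2S)-but-3-en-2-yl]-3-methyl-1,2-dioxan-3-yl]methanol
Conditions: CsOH·H2O (1.1 equiv), DMF, 0 °C
Reagents that add atoms: none
Why: Intramolecular alkylation of a hydroperoxide (6-exo-tet): one equivalent of base deprotonates only the more acidic hydroperoxide, whose weakly basic and strongly nucleophilic anion displaces the mesylate with inversion and sets C14. Leaving the primary alcohol protonated avoids fragmentation of the β-hydroperoxy alkoxide.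

Step 23
Reactants: 32 [(3S,6R)-6-[(2S)-but-3-en-2-yl]-3-methyl-1,2-dioxan-3-yl]methanol
Product: 34 (2R)-2-[(3R,6S)-6-(hydroxymethyl)-6-methyl-1,2-dioxan-3-yl]propanoic acid, via hydroxy aldehyde 33 (not isolated)
Conditions: O3, CH2Cl2/MeOH, −78 °C; Me2S; then NaClO2, NaH2PO4, 2-methylbut-2-ene, t-BuOH/H2O, 0 °C → rt
Reagents that add atoms: ozone, [O-][O+]=O; sodium chlorite, [Na+].[O-]Cl=O
Why: Ozonolysis and Pinnick oxidation turn the vinyl group into the carboxyl group under neutral to weakly acidic conditions; the dialkyl peroxide, the primary alcohol and the α-centre C15 are not affected (the C15 descriptor changes only by the priority rules).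

Step 24
Reactants: 34 (2R)-2-[(3R,6S)-6-(hydroxymethyl)-6-methyl-1,2-dioxan-3-yl]propanoic acid
Product: 35 methyl (2R)-2-[(3R,6S)-6-(hydroxymethyl)-6-methyl-1,2-dioxan-3-yl]propanoate
Conditions: Me3SiCHN2 (1.3 equiv), toluene/MeOH (4:1), 0 °C
Reagents that add atoms: (trimethylsilyl)diazomethane, C[Si](C)(C)C=[N+]=[N-]
Why: Neutral esterification; base, which could open the β-peroxy acid by elimination, is avoided.

Step 25
Reactants: 35 methyl (2R)-2-[(3R,6S)-6-(hydroxymethyl)-6-methyl-1,2-dioxan-3-yl]propanoate
Product: 36 methyl (2R)-2-[(3R,6S)-6-formyl-6-methyl-1,2-dioxan-3-yl]propanoate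
Conditions: Dess–Martin periodinane (1.3 equiv), NaHCO3, CH2Cl2, 0 °C → rt
Reagents that add atoms: none
Why: Mild oxidation of the neopentyl-type primary alcohol; the aldehyde has no α-hydrogen and cannot enolise, and the oxidant does not attack the peroxide.

### Part 6: union and end game

Step 26
Reactants: 23 {[(4aR,8aS)-1,1,3,6-tetramethyl-1,4,4a,7,8,8a-hexahydronaphthalen-2-yl]methyl}triphenylphosphonium bromide; 36 methyl (2R)-2-[(3R,6S)-6-formyl-6-methyl-1,2-dioxan-3-yl]propanoate
Product: 38 methyl (2R)-2-[(3R,6S)-6-methyl-6-{2-[(4aR,8aS)-1,1,3,6-tetramethyl-1,4,4a,7,8,8a-hexahydronaphthalen-2-yl]ethenyl}-1,2-dioxan-3-yl]propanoate (E/Z mixture), via phosphonium ylide 37 (not isolated)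
Conditions: 23 (1.2 equiv), NaHMDS (1.15 equiv), THF, −78 → 0 °C; then 36, −78 °C → rt
Reagents that add atoms: none
Why: Wittig olefination with a β-cyclogeranyl-type allylic ylide and an activated α-oxygenated aldehyde; the base is fully consumed before 36 is added, so the ester α-hydrogen at C15 is not exposed to it. The geometry of the new alkene is irrelevant.

Step 27
Reactants: 38 methyl (2R)-2-[(3R,6S)-6-methyl-6-{2-[(4aR,8aS)-1,1,3,6-tetramethyl-1,4,4a,7,8,8a-hexahydronaphthalen-2-yl]ethenyl}-1,2-dioxan-3-yl]propanoate
Product: 39 methyl (2R)-2-[(3R,6R)-6-methyl-6-{2-[(4aR,8aS)-1,1,3,6-tetramethyl-1,4,4a,7,8,8a-hexahydronaphthalen-2-yl]ethyl}-1,2-dioxan-3-yl]propanoate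
Conditions: KO2C–N=N–CO2K (excess, in portions), AcOH, MeOH/CH2Cl2, 0 °C → rt
Reagents that add atoms: none
Why: Diimide transfers hydrogen in a concerted syn fashion and reduces the disubstituted C9=C10 bond much faster than the trisubstituted and tetrasubstituted alkenes; unlike catalytic hydrogenation it does not cleave the O–O bond.

Step 28
Reactants: 39 methyl (2R)-2-[(3R,6R)-6-methyl-6-{2-[(4aR,8aS)-1,1,3,6-tetramethyl-1,4,4a,7,8,8a-hexahydronaphthalen-2-yl]ethyl}-1,2-dioxan-3-yl]propanoate
Product: 40 (2R)-2-[(3R,6R)-6-methyl-6-{2-[(4aR,8aS)-1,1,3,6-tetramethyl-1,4,4a,7,8,8a-hexahydronaphthalen-2-yl]ethyl}-1,2-dioxan-3-yl]propanoic acid (target)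
Conditions: LiOH·H2O (3 equiv), THF/MeOH/H2O, 0 °C → rt; then 1 M HCl to pH 3
Reagents that add atoms: lithium hydroxide, [Li+].[OH-]
Why: Saponification of the methyl ester; hydroxide at low temperature attacks the carbonyl faster than it enolises the ester, so C15 and the β-peroxy linkage should survive.

## Compound list

1 | (R)-linalool, (3R)-3,7-dimethylocta-1,6-dien-3-ol | CC(C)=CCC[C@@](C)(O)C=C | starting material
2 | (5R)-5-ethenyl-5-methyloxolan-2-ol (anomer mixture) | C[C@]1(C=C)CCC(O)O1 | intermediate
3 | (methoxymethyl)triphenylphosphonium chloride | [Cl-].COC[P+](c1ccccc1)(c1ccccc1)c1ccccc1 | starting material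
4 | (methoxymethylidene)triphenylphosphorane | COC=P(c1ccccc1)(c1ccccc1)c1ccccc1 | intermediate
5 | (3R)-7-methoxy-3-methylhepta-1,6-dien-3-ol (E/Z mixture at C6=C7) | COC=CCC[C@@](C)(O)C=C | intermediate
6 | (6R)-6-ethenyl-6-methyloxan-2-ol (anomer mixture) | C[C@]1(C=C)CCCC(O)O1 | intermediate
7 | (6R)-6-ethenyl-6-methyloxan-2-one | C[C@]1(C=C)CCCC(=O)O1 | intermediate
8 | pent-1-en-4-yne | C=CCC#C | starting material
9 | dimethyl[(1E)-2-methylpenta-1,4-dien-1-yl]alumane | C=CC/C(C)=C/[Al](C)C | intermediate
10 | (2E)-3-methylhexa-2,5-dien-1-ol | C=CC/C(C)=C/CO | intermediate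
11 | tert-butyl{[(2E)-3-methylhexa-2,5-dien-1-yl]oxy}diphenylsilane | C=CC/C(C)=C/CO[Si](c1ccccc1)(c1ccccc1)C(C)(C)C | intermediate
12 | (6R)-6-[(1E,4E)-6-{[tert-butyl(diphenyl)silyl]oxy}-4-methylhexa-1,4-dien-1-yl]-6-methyloxan-2-one | C[C@]1(/C=C/C/C(C)=C/CO[Si](c2ccccc2)(c2ccccc2)C(C)(C)C)CCCC(=O)O1 | intermediate
13 | tert-butyl{[(2E,5E)-3-methyl-6-[(2R)-2-methyl-6-(trimethylsilyloxy)-3,4-dihydro-2H-pyran-2-yl]hexa-2,5-dien-1-yl]oxy}diphenylsilane (silyl ketene acetal) | C[C@]1(/C=C/C/C(C)=C/CO[Si](c2ccccc2)(c2ccccc2)C(C)(C)C)CCC=C(O[Si](C)(C)C)O1 | intermediate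
14 | trimethylsilyl (1S,2R)-2-[(2E)-4-{[tert-butyl(diphenyl)silyl]oxy}-2-methylbut-2-en-1-yl]-4-methylcyclohex-3-ene-1-carboxylate | CC1=C[C@@H](C/C(C)=C/CO[Si](c2ccccc2)(c2ccccc2)C(C)(C)C)[C@@H](C(=O)O[Si](C)(C)C)CC1 | intermediate
15 | (1S,2R)-2-[(2E)-4-{[tert-butyl(diphenyl)silyl]oxy}-2-methylbut-2-en-1-yl]-4-methylcyclohex-3-ene-1-carboxylic acid | CC1=C[C@@H](C/C(C)=C/CO[Si](c2ccccc2)(c2ccccc2)C(C)(C)C)[C@@H](C(=O)O)CC1 | intermediate
16 | methyl (1S,2R)-2-[(2E)-4-{[tert-butyl(diphenyl)silyl]oxy}-2-methylbut-2-en-1-yl]-4-methylcyclohex-3-ene-1-carboxylate | CC1=C[C@@H](C/C(C)=C/CO[Si](c2ccccc2)(c2ccccc2)C(C)(C)C)[C@@H](C(=O)OC)CC1 | intermediate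
17 | 2-[(1S,2R)-2-[(2E)-4-{[tert-butyl(diphenyl)silyl]oxy}-2-methylbut-2-en-1-yl]-4-methylcyclohex-3-en-1-yl]propan-2-ol | CC1=C[C@@H](C/C(C)=C/CO[Si](c2ccccc2)(c2ccccc2)C(C)(C)C)[C@@H](C(C)(C)O)CC1 | intermediate
18 | tert-butyl{[(4aS,8aS)-1,1,3,6-tetramethyl-1,2,4a,7,8,8a-hexahydronaphthalen-2-yl]methoxy}diphenylsilane (C2 epimers; main isomer of the alkene-isomer mixture) | CC1=C[C@H]2C=C(C)C(CO[Si](c3ccccc3)(c3ccccc3)C(C)(C)C)C(C)(C)[C@H]2CC1 | intermediate
19 | [(4aS,8aS)-1,1,3,6-tetramethyl-1,2,4a,7,8,8a-hexahydronaphthalen-2-yl]methanol (C2 epimers; main isomer of the mixture) | CC1=C[C@H]2C=C(C)C(CO)C(C)(C)[C@H]2CC1 | intermediate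
20 | (4aS,8aS)-1,1,3,6-tetramethyl-1,2,4a,7,8,8a-hexahydronaphthalene-2-carbaldehyde (C2 epimers; main isomer of the mixture) | CC1=C[C@H]2C=C(C)C(C=O)C(C)(C)[C@H]2CC1 | intermediate
21 | (4aR,8aS)-1,1,3,6-tetramethyl-1,4,4a,7,8,8a-hexahydronaphthalene-2-carbaldehyde | CC1=C[C@H]2CC(C)=C(C=O)C(C)(C)[C@H]2CC1 | intermediate
22 | [(4aR,8aS)-1,1,3,6-tetramethyl-1,4,4a,7,8,8a-hexahydronaphthalen-2-yl]methanol | CC1=C[C@H]2CC(C)=C(CO)C(C)(C)[C@H]2CC1 | intermediate
23 | {[(4aR,8aS)-1,1,3,6-tetramethyl-1,4,4a,7,8,8a-hexahydronaphthalen-2-yl]methyl}triphenylphosphonium bromide | CC1=C[C@H]2CC(C)=C(C[P+](c3ccccc3)(c3ccccc3)c3ccccc3)C(C)(C)[C@H]2CC1.[Br-] | intermediate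
24 | (S)-2-methylglycidol, [(2S)-2-methyloxiran-2-yl]methanol | C[C@]1(CO)CO1 | starting material
25 | [(2R)-2-methyloxiran-2-yl]methyl 4-methylbenzenesulfonate | C[C@]1(COS(=O)(=O)c2ccc(C)cc2)CO1 | intermediate
26 | (2R)-2-hydroxy-2-methylhept-6-en-1-yl 4-methylbenzenesulfonate | C=CCCC[C@@](C)(O)COS(=O)(=O)c1ccc(C)cc1 | intermediate
27 | (2R)-2-(but-3-en-1-yl)-2-methyloxirane | C[C@]1(CO1)CCC=C | intermediate
28 | 3-[(2R)-2-methyloxiran-2-yl]propanal | C[C@]1(CO1)CCC=O | intermediate
29 | (3S,4S)-3-methyl-6-[(2R)-2-methyloxiran-2-yl]hex-1-en-4-ol | C[C@]1(CO1)CC[C@H](O)[C@@H](C)C=C | intermediate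
30 | (3S,4S)-3-methyl-6-[(2R)-2-methyloxiran-2-yl]hex-1-en-4-yl methanesulfonate | C[C@]1(CO1)CC[C@H](OS(C)(=O)=O)[C@@H](C)C=C | intermediate
31 | (3S,4S,7S)-7-hydroperoxy-8-hydroxy-3,7-dimethyloct-1-en-4-yl methanesulfonate | OC[C@@](C)(OO)CC[C@H](OS(C)(=O)=O)[C@@H](C)C=C | intermediate
32 | [(3S,6R)-6-[(2S)-but-3-en-2-yl]-3-methyl-1,2-dioxan-3-yl]methanol | OC[C@]1(C)CC[C@H]([C@@H](C)C=C)OO1 | intermediate
33 | (2R)-2-[(3R,6S)-6-(hydroxymethyl)-6-methyl-1,2-dioxan-3-yl]propanal | OC[C@]1(C)CC[C@H]([C@@H](C)C=O)OO1 | intermediate
34 | (2R)-2-[(3R,6S)-6-(hydroxymethyl)-6-methyl-1,2-dioxan-3-yl]propanoic acid | OC[C@]1(C)CC[C@H]([C@@H](C)C(=O)O)OO1 | intermediate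
35 | methyl (2R)-2-[(3R,6S)-6-(hydroxymethyl)-6-methyl-1,2-dioxan-3-yl]propanoate | OC[C@]1(C)CC[C@H]([C@@H](C)C(=O)OC)OO1 | intermediate
36 | methyl (2R)-2-[(3R,6S)-6-formyl-6-methyl-1,2-dioxan-3-yl]propanoate | O=C[C@]1(C)CC[C@H]([C@@H](C)C(=O)OC)OO1 | intermediate
37 | {[(4aR,8aS)-1,1,3,6-tetramethyl-1,4,4a,7,8,8a-hexahydronaphthalen-2-yl]methylidene}triphenylphosphorane | CC1=C[C@H]2CC(C)=C(C=P(c3ccccc3)(c3ccccc3)c3ccccc3)C(C)(C)[C@H]2CC1 | intermediate
38 | methyl (2R)-2-[(3R,6S)-6-methyl-6-{2-[(4aR,8aS)-1,1,3,6-tetramethyl-1,4,4a,7,8,8a-hexahydronaphthalen-2-yl]ethenyl}-1,2-dioxan-3-yl]propanoate (E/Z mixture) | CC1=C[C@H]2CC(C)=C(C=C[C@]3(C)CC[C@H]([C@@H](C)C(=O)OC)OO3)C(C)(C)[C@H]2CC1 | intermediate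
39 | methyl (2R)-2-[(3R,6R)-6-methyl-6-{2-[(4aR,8aS)-1,1,3,6-tetramethyl-1,4,4a,7,8,8a-hexahydronaphthalen-2-yl]ethyl}-1,2-dioxan-3-yl]propanoate | CC1=C[C@H]2CC(C)=C(CC[C@]3(C)CC[C@H]([C@@H](C)C(=O)OC)OO3)C(C)(C)[C@H]2CC1 | intermediate
40 | (2R)-2-[(3R,6R)-6-methyl-6-{2-[(4aR,8aS)-1,1,3,6-tetramethyl-1,4,4a,7,8,8a-hexahydronaphthalen-2-yl]ethyl}-1,2-dioxan-3-yl]propanoic acid | CC1=C[C@H]2CC(C)=C(CC[C@]3(C)CC[C@H]([C@@H](C)C(=O)O)OO3)C(C)(C)[C@H]2CC1 | target

## Step count and least certain steps

Total step count: 28. Longest linear sequence: 16 steps (from 1 through steps 1–4, 7–15 and 26–28). The dioxane branch has 10 steps before the union and the chain partner 2.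

**Step 8 (key step).**
- What may go wrong: the lactone enolate may be silylated on carbon instead of oxygen, or the ketene acetal may be hydrolysed or decompose before the strained boat rearrangement is complete, since that rearrangement needs prolonged heating. Loss of stereochemical fidelity is not expected, because no second transition-state geometry is open.
- Fallback: it sets out from 11 and returns at 17. Cross-metathesis of 11 with but-3-en-2-one should give (3E,6E)-8-{[tert-butyl(diphenyl)silyl]oxy}-6-methylocta-3,6-dien-2-one F1. Wittig methylenation gives tert-butyl{[(2E,5E)-3,7-dimethylocta-2,5,7-trien-1-yl]oxy}diphenylsilane F2. An endo Diels–Alder reaction of F2 with 2,2,2-trifluoroethyl acrylate under a chiral oxazaborolidinium catalyst, with the catalyst enantiomer chosen for the (1S,2R) series, gives 2,2,2-trifluoroethyl (1S,2R)-2-[(2E)-4-{[tert-butyl(diphenyl)silyl]oxy}-2-methylbut-2-en-1-yl]-4-methylcyclohex-3-ene-1-carboxylate F3. Treating F3 with methyllithium and CeCl3 as in step 10 gives 17.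

**Step 11.**
- What may go wrong: the Lewis acid may ionise the allylic silyl ether instead of the carbinol. The proton released on termination may move the ring A alkene. A hydride shift from C8a to the C1 cation would erase the C8a configuration. Simple elimination may compete with ring closure.
- Fallback: it sets out from 15 and returns at 18, and avoids acid altogether. Methyllithium converts 15 into 1-[(1S,2R)-2-[(2E)-4-{[tert-butyl(diphenyl)silyl]oxy}-2-methylbut-2-en-1-yl]-4-methylcyclohex-3-en-1-yl]ethan-1-one F4. Wittig methylenation at low temperature gives tert-butyl({(2E)-3-methyl-4-[(1R,6S)-3-methyl-6-(prop-1-en-2-yl)cyclohex-2-en-1-yl]but-2-en-1-yl}oxy)diphenylsilane F5. Hydrogen-atom transfer from a cobalt hydride to the 1,1-disubstituted alkene of F5 then generates the C1 radical selectively. The conditions are [N,N′-bis(3,5-di-tert-butylsalicylidene)-1,2-cyclohexanediaminato]cobalt (divalent cobalt) as catalyst, a silane and an N-fluoropyridinium oxidant. Radical–polar crossover and closure onto C2 should give the alkene isomers 18, which converge as before.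

**Step 7.**
- What may go wrong: conversion may stay low because the vinyl group sits on a fully substituted, acyloxy-bearing carbon, while the partner is consumed by homodimerisation or its skipped diene is isomerised by ruthenium hydrides.
- Fallback: it sets out from 7 and returns at 12. Methanolysis of 7 (NaOMe, MeOH) gives methyl (5R)-5-hydroxy-5-methylhept-6-enoate F6, whose free tertiary allylic alcohol is a much better metathesis partner. Cross-metathesis with 11 gives methyl (5R,6E,9E)-11-{[tert-butyl(diphenyl)silyl]oxy}-5-hydroxy-5,9-dimethylundeca-6,9-dienoate F7. Acid-catalysed lactonisation with loss of methanol returns 12.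

**Step 21 (with step 22).**
- What may go wrong: the epoxide opening may gain carbocation character and lose part of the C11 configuration. In the following ring closure, elimination of the β-branched mesylate may compete with substitution.
- Fallback: it sets out from 30 and returns at 32, and reverses the order of the two C–O bond formations. Displacement of the mesylate by 2-methoxypropan-2-yl hydroperoxide (CsOH, DMF) with inversion gives (2R)-2-[(3R,4S)-3-[(2-methoxypropan-2-yl)peroxy]-4-methylhex-5-en-1-yl]-2-methyloxirane F8. Mild acid unmasks (2R)-2-[(3R,4S)-3-hydroperoxy-4-methylhex-5-en-1-yl]-2-methyloxirane F9. Under acid catalysis the hydroperoxide opens the epoxide intramolecularly at C11 (6-exo, inversion) to give 32.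

**Step 26.**
- What may go wrong: the ylide and the aldehyde are both hindered, so addition may be slow. This leaves time for the basic ylide to deprotonate C15 and open the dioxane by β-elimination.
- Fallback: it sets out from 22 and returns at 38. PBr3 gives (4aR,8aS)-2-(bromomethyl)-1,1,3,6-tetramethyl-1,4,4a,7,8,8a-hexahydronaphthalene F10. An Arbuzov reaction with triethyl phosphite gives diethyl {[(4aR,8aS)-1,1,3,6-tetramethyl-1,4,4a,7,8,8a-hexahydronaphthalen-2-yl]methyl}phosphonate F11. Its smaller and more nucleophilic sodium anion undergoes Horner–Wadsworth–Emmons olefination with 36 at low temperature to give 38.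

## Further compounds

F1 | step 8 | (3E,6E)-8-{[tert-butyl(diphenyl)silyl]oxy}-6-methylocta-3,6-dien-2-one | CC(=O)/C=C/C/C(C)=C/CO[Si](c1ccccc1)(c1ccccc1)C(C)(C)C
F2 | step 8 | tert-butyl{[(2E,5E)-3,7-dimethylocta-2,5,7-trien-1-yl]oxy}diphenylsilane | C=C(C)/C=C/C/C(C)=C/CO[Si](c1ccccc1)(c1ccccc1)C(C)(C)C
F3 | step 8 | 2,2,2-trifluoroethyl (1S,2R)-2-[(2E)-4-{[tert-butyl(diphenyl)silyl]oxy}-2-methylbut-2-en-1-yl]-4-methylcyclohex-3-ene-1-carboxylate | CC1=C[C@@H](C/C(C)=C/CO[Si](c2ccccc2)(c2ccccc2)C(C)(C)C)[C@@H](C(=O)OCC(F)(F)F)CC1
F4 | step 11 | 1-[(1S,2R)-2-[(2E)-4-{[tert-butyl(diphenyl)silyl]oxy}-2-methylbut-2-en-1-yl]-4-methylcyclohex-3-en-1-yl]ethan-1-one | CC1=C[C@@H](C/C(C)=C/CO[Si](c2ccccc2)(c2ccccc2)C(C)(C)C)[C@@H](C(C)=O)CC1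
F5 | step 11 | tert-butyl({(2E)-3-methyl-4-[(1R,6S)-3-methyl-6-(prop-1-en-2-yl)cyclohex-2-en-1-yl]but-2-en-1-yl}oxy)diphenylsilane | CC1=C[C@@H](C/C(C)=C/CO[Si](c2ccccc2)(c2ccccc2)C(C)(C)C)[C@@H](C(C)=C)CC1
F6 | step 7 | methyl (5R)-5-hydroxy-5-methylhept-6-enoate | COC(=O)CCC[C@@](C)(O)C=C
F7 | step 7 | methyl (5R,6E,9E)-11-{[tert-butyl(diphenyl)silyl]oxy}-5-hydroxy-5,9-dimethylundeca-6,9-dienoate | COC(=O)CCC[C@@](C)(O)/C=C/C/C(C)=C/CO[Si](c1ccccc1)(c1ccccc1)C(C)(C)C
F8 | step 21 | (2R)-2-[(3R,4S)-3-[(2-methoxypropan-2-yl)peroxy]-4-methylhex-5-en-1-yl]-2-methyloxirane | C[C@]1(CO1)CC[C@@H](OOC(C)(C)OC)[C@@H](C)C=C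
F9 | step 21 | (2R)-2-[(3R,4S)-3-hydroperoxy-4-methylhex-5-en-1-yl]-2-methyloxirane | C[C@]1(CO1)CC[C@@H](OO)[C@@H](C)C=C
F10 | step 26 | (4aR,8aS)-2-(bromomethyl)-1,1,3,6-tetramethyl-1,4,4a,7,8,8a-hexahydronaphthalene | CC1=C[C@H]2CC(C)=C(CBr)C(C)(C)[C@H]2CC1
F11 | step 26 | diethyl {[(4aR,8aS)-1,1,3,6-tetramethyl-1,4,4a,7,8,8a-hexahydronaphthalen-2-yl]methyl}phosphonate | CC1=C[C@H]2CC(C)=C(CP(=O)(OCC)OCC)C(C)(C)[C@H]2CC1
A1 | alternative 1 | 3-{[(4-methoxybenzyl)oxy]methyl}-2,4,4-trimethylcyclohexa-2,5-dien-1-one | CC1=C(COCc2ccc(OC)cc2)C(C)(C)C=CC1=O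
A2 | alternative 1 | tert-butyl(dimethyl){[(1E)-2-methylbuta-1,3-dien-1-yl]oxy}silane | C=C/C(C)=C/O[Si](C)(C)C(C)(C)C
A3 | alternative 1 | cis-fused 5-[(tert-butyldimethylsilyl)oxy]-2-{[(4-methoxybenzyl)oxy]methyl}-1,1,3,6-tetramethyl-4a,5,8,8a-tetrahydronaphthalen-4(1H)-one | CC1=CC[C@H]2[C@@H]([C@@H]1O[Si](C)(C)C(C)(C)C)C(=O)C(C)=C(COCc1ccc(OC)cc1)C2(C)C
A4 | alternative 2 | (2E,5E)-7-(diphosphooxy)-3,7,11-trimethyldodeca-2,5,10-trien-1-yl acetate (C7 configuration lost on ionisation and left open) | CC(C)=CCCC(C)(OP(=O)(O)OP(=O)(O)O)/C=C/C/C(C)=C/COC(C)=O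
A5 | alternative 2 | [(4aR,8aS)-1,1,3,6-tetramethyl-1,4,4a,7,8,8a-hexahydronaphthalen-2-yl]methyl acetate | CC1=C[C@H]2CC(C)=C(COC(C)=O)C(C)(C)[C@H]2CC1
A6 | alternative 3 | (2E,5E)-3,7-dimethylocta-2,5,7-trien-1-yl acetate | C=C(C)/C=C/C/C(C)=C/COC(C)=O
A7 | alternative 3 | 2,2,2-trifluoroethyl prop-2-enoate | C=CC(=O)OCC(F)(F)F
A8 | alternative 3 | 2,2,2-trifluoroethyl (1S,2R)-2-[(2E)-4-acetoxy-2-methylbut-2-en-1-yl]-4-methylcyclohex-3-ene-1-carboxylate | CC1=C[C@@H](C/C(C)=C/COC(C)=O)[C@@H](C(=O)OCC(F)(F)F)CC1
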